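Target made in this flask while solid substrate remains cannot reach the crystals without first standing in solution beside the solid that attacks it.

    solid reagent ⇌ partner, rate k1*(cs1 - [partner]) while solid is left; crystals form when [partner] > cs1 (cs1 = 0.12 M, k1 = 8.5 × 10⁻⁵ /s)
    dissolved substrate + partner → target (k2 = 0.0071 /M/s)
    solid substrate ⇌ dissolved substrate, rate k3*(cs3 - [dissolved substrate]) while solid is left; crystals form when [dissolved substrate] > cs3 (cs3 = 16 mM, k3 = 0.0012 /s)
    crystals ⇌ target, rate k4*(cs4 - [target]) while solid is left; crystals form when [target] > cs4 (cs4 = 3.8 mM, k4 = 3.2 × 10⁻⁴ /s)
    solid substrate + target → side product (k5 = 1.7 × 10⁻⁴ /M/s)

solid substrate 0.20 M; solid reagent 2.50 equiv; time 30 h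

- percentages count the solid substrate that a species holds: one side product counts as two
- target is meant together with its crystals
- solid, in amounts per volume of the solution: solid substrate, crystals, solid reagent
- at the start none of the solid reagent is in solution
- at the start none of the solid substrate is in solution
- dissolved substrate means what is dissolved; the solid is not counted in it
- run time (flask): 30 h

- the target and crystals together standing at 30 h, as a percentage of the solid substrate charged
- concentration of dissolved substrate in solution at 30 h, in percent of saturation

1. While both solids remain, I take a steady state: each solid dissolves as fast as the coupling of dissolved substrate with partner consumes it. Setting the three rates equal gives a quadratic, and its root is the feed F = 18.2 mM/h.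

2. At this feed the solid substrate lasts about 11.0 h, which is shorter than the run of 30 h. Its amount falls steadily, and each side product counts twice. So with P the level of dissolved target, the share of the charge lost is L = 1.7 × 10⁻⁴ /M/s × charge × P / F.

3. The zero of my scale is a flask whose crystals take up target at once, so P is the solubility 3.8 mM and L is 2.55%. The other extreme has no crystals: target piles up in solution, and the same reckoning, in which the attack consumes neither solid nor target, gives an overestimate of 44.8%.

4. The real flask lies between them. Crystals relax the excess in 0.868 h, far shorter than the life of the solid, so the excess holds steady at F divided by the crystal coefficient and P = 19.6 mM. This gives the loss share, my selectivity loss, L = 13.2%, and I commit to y = 86.8%.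

5. Once the solid is gone, dissolved substrate decays on partner of about 0.0605 M or more, so sat at the end of the run is <0.001%.

The forecast gives 90% and 0%, holding that “the side product alone sets the yield”. Its yield is higher than mine by 3.2 percentage points.

The flask gives 90.9% and 0%, and with the attack of solid substrate on target struck out, the answer to y is 100%. At 30.0 h side product holds 9.07%, against my loss share of 13.2%. At fixed feed and fixed P, the loss share grows in step with the charge. For a neighbour flask charged with 0.50 M it therefore reads 32.9%, or 22.7% when I start from this flask's reading. That neighbour ends with 22.0% of side product.

The numbers of this flask are assumed; what happens was integrated by code.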